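## Retrosynthetic overview

1. Atom labels used throughout: C1 = methyl-bearing ring-fusion carbon, C2/C3 = cyclopentane CH2, C4 = C(OH)(iPr), C5 = ring-fusion CH, C6 = aroyloxy carbon, C7 = CH2, C8=C9 = ring alkene (methyl on C8), C10 = isovaleryloxy carbon. The two esters go on last: C6 first, C10 after desilylation.
2. Seven-membered ring last: C8=C9 by ring-closing metathesis of a vinyl arm (on C10) and a methallyl arm (on C6); C6–C7 by reagent-controlled methallylboration of a C6 aldehyde.
3. Five-membered ring first (key step): C4–C5 by SmI2 ketyl–olefin 5-exo cyclisation, the isopropyl-ketone carbon acting as a nucleophilic ketyl toward the vinyl group on C1; O2 capture of the alkylsamarium gives the C6 oxygen. This sets C4 and C5.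
4. Acyclic precursor: isopropyl ketone from the prenyl end (epoxidation, Meinwald shift); the C10–C1 bond and both its stereocentres from catalytic asymmetric addition of (Z)-neryl trichlorosilane to acrolein.
5. Building blocks: nerol, acrolein, 2-methylallylmagnesium chloride, 4-acetoxybenzoyl chloride, 3-methylbutanoyl chloride.

Assumption: the target is taken exactly as drawn, i.e. (3S,3aS,4R,8S,8aS) in azulene numbering (C1 S, C4 S, C5 S, C6 R, C10 S in the labels above); the chiral bisphosphoramide of step 3 is a known catalyst prepared separately.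

## Route

Step 1
Reactants: 1 nerol [(2Z)-3,7-dimethylocta-2,6-dien-1-ol]
Product: 2 neryl chloride [(2Z)-1-chloro-3,7-dimethylocta-2,6-diene]
Conditions: NCS, Me2S, CH2Cl2, −40 °C to 0 °C
Reagents that add atoms: N-chlorosuccinimide, O=C1CCC(=O)N1Cl
Why: Corey–Kim chlorination, in which chloride displaces the alkoxysulfonium ion at the primary allylic carbon (SN2), so the Z-alkene is neither moved nor isomerised; no stereocentre is formed.

Step 2
Reactants: 2 neryl chloride
Product: 3 neryl trichlorosilane [trichloro[(2Z)-3,7-dimethylocta-2,6-dien-1-yl]silane]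
Conditions: HSiCl3, CuCl (5 mol %), iPr2NEt, Et2O, 0 °C to rt; distil
Reagents that add atoms: trichlorosilane, Cl[SiH](Cl)Cl
Why: CuCl/amine-promoted silylation of an allylic chloride with HSiCl3 substitutes at the primary carbon with retention of the Z-geometry, giving the γ,γ-disubstituted allylsilane needed for a closed transition state.

Step 3
Reactants: 3 neryl trichlorosilane; 4 acrolein (prop-2-enal)
Product: 6 (3S,4S)-4-ethenyl-4,8-dimethylnona-1,7-dien-3-ol, via trichlorosilyl ether 5 (not isolated)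
Conditions: Denmark's 2,2′-bispyrrolidine-derived bisphosphoramide (5 mol %, the enantiomer that directs Re-face addition, expected (S,S)), iPr2NEt, CH2Cl2, −78 °C; then sat. aq. NaHCO3
Reagents that add atoms: none
Why: Lewis-base-catalysed Denmark allylation through a closed chair transition state of the hexacoordinate siliconate: the silane reacts at its γ-carbon with the vinyl group of acrolein equatorial, so the Z-geometry gives the syn (like) pair, and the catalyst selects the Re face of the aldehyde, setting C10 (S) and the quaternary C1 (S) together.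

Step 4
Reactants: 6 (3S,4S)-4-ethenyl-4,8-dimethylnona-1,7-dien-3-ol
Product: 7 tert-butyl{[(3S,4S)-4-ethenyl-4,8-dimethylnona-1,7-dien-3-yl]oxy}dimethylsilane
Conditions: TBSOTf, 2,6-lutidine, CH2Cl2, −78 °C to 0 °C
Reagents that add atoms: tert-butyldimethylsilyl trifluoromethanesulfonate, CC(C)(C)[Si](C)(C)OS(=O)(=O)C(F)(F)F
Why: silyl ether formation with the triflate silylates the hindered neopentyl-type alcohol; this keeps the C10 oxygen from opening the epoxide in step 6 and lets it be acylated last, with no change at any stereocentre.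

Step 5
Reactants: 7 silyl ether
Product: 8 tert-butyl{[(3S,4S)-6-(3,3-dimethyloxiran-2-yl)-4-ethenyl-4-methylhex-1-en-3-yl]oxy}dimethylsilane (both epimers at the oxirane CH)
Conditions: mCPBA (1.05 equiv), NaHCO3, CH2Cl2, −20 °C to 0 °C
Reagents that add atoms: 3-chloroperbenzoic acid, OOC(=O)c1cccc(Cl)c1
Why: Prilezhaev epoxidation, in which the peracid takes the electron-rich trisubstituted alkene far faster than the two monosubstituted vinyl groups; the new oxirane centre forms unselectively but is erased in step 6.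

Step 6
Reactants: 8 epoxide
Product: 9 (6S,7S)-7-[(tert-butyldimethylsilyl)oxy]-6-ethenyl-2,6-dimethylnon-8-en-3-one
Conditions: BF3·OEt2 (0.3 equiv), CH2Cl2, −78 °C
Reagents that add atoms: none
Why: Meinwald rearrangement, in which Lewis-acid opening at the tertiary oxirane carbon is followed by a 1,2-hydride shift to give the isopropyl ketone; the monosubstituted vinyl groups are too poor as π-nucleophiles to intercept the cation, and C1 and C10 are untouched.

Step 7
Reactants: 9 isopropyl ketone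
Product: 11 (1S,2S,3S)-3-[(1S)-1-[(tert-butyldimethylsilyl)oxy]prop-2-en-1-yl]-2-(hydroxymethyl)-3-methyl-1-(propan-2-yl)cyclopentan-1-ol, via alkylsamarium alkoxide 10 (not isolated)
Conditions: SmI2 (4.5 equiv), HMPA, THF, 0 °C to rt; then dry O2, −78 °C to 0 °C; sat. aq. NH4Cl
Reagents that add atoms: dioxygen, O=O
Why: SmI2-promoted ketyl–olefin 5-exo-trig radical cyclisation (Molander type) followed by oxygenation of the alkylsamarium (key step): the ketone carbon attacks the vinyl group on C1 as a nucleophilic ketyl radical anion; in the chair-like Beckwith–Houk transition state the bulky silyloxyallyl arm on C1 sits pseudo-equatorial so the new CH2 ends trans to it (C5), the HMPA-solvated samarium alkoxide lies anti to the alkene so the hydroxyl ends trans to C6 (C4), and O2 turns the C6–Sm bond into C6–OH.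

Step 8
Reactants: 11 diol
Product: 12 (1R,2S,5S)-2-[(1S)-1-[(tert-butyldimethylsilyl)oxy]prop-2-en-1-yl]-5-hydroxy-2-methyl-5-(propan-2-yl)cyclopentane-1-carbaldehyde
Conditions: TEMPO (10 mol %), PhI(OAc)2, CH2Cl2, rt
Reagents that add atoms: none
Why: oxoammonium (TEMPO/PhI(OAc)2) oxidation takes only the primary alcohol, the tertiary hydroxyl cannot be oxidised, and the near-neutral medium avoids retro-aldol cleavage and epimerisation at C5 (its descriptor changes to R only through priorities).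

Step 9
Reactants: 12 aldehyde
Product: 14 (1S,2S,3S)-3-[(1S)-1-[(tert-butyldimethylsilyl)oxy]prop-2-en-1-yl]-2-[(1R)-1-hydroxy-3-methylbut-3-en-1-yl]-3-methyl-1-(propan-2-yl)cyclopentan-1-ol, via diisopinocampheylborinate 13 (not isolated)
Conditions: (+)-Ipc2BOMe [from (−)-α-pinene], 2-methylallylmagnesium chloride, Et2O, 0 °C; then 12, −78 °C; then NaOH, H2O2, 0 °C
Reagents that add atoms: 2-methylallylmagnesium chloride, CC(=C)C[Mg]Cl
Why: Brown asymmetric methallylboration through a Zimmerman–Traxler chair under reagent control: the borane derived from (−)-α-pinene adds to the Re face of the aldehyde and sets C6 (R).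

Step 10
Reactants: 14 triene diol
Product: 15 (3S,3aS,4R,8S,8aS)-8-[(tert-butyldimethylsilyl)oxy]-6,8a-dimethyl-3-(propan-2-yl)-1,2,3,3a,4,5,8,8a-octahydroazulene-3,4-diol
Conditions: second-generation Grubbs catalyst, (H2IMes)(PCy3)Cl2Ru=CHPh (5 mol %), toluene, 80 °C
Reagents that add atoms: none
Why: ring-closing metathesis joins the vinyl group on C10 and the 1,1-disubstituted methallyl alkene into the seven-membered ring with the trisubstituted C8=C9 alkene, releasing ethylene; the two arms are trans on the cyclopentane, so the bicycle is trans-fused and no stereocentre is touched.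

Step 11
Reactants: 15 bicyclic diol
Product: 16 [(3S,3aS,4R,8S,8aS)-8-[(tert-butyldimethylsilyl)oxy]-3-hydroxy-6,8a-dimethyl-3-(propan-2-yl)-1,2,3,3a,4,5,8,8a-octahydroazulen-4-yl] 4-(acetyloxy)benzoate
Conditions: 4-acetoxybenzoyl chloride, pyridine, DMAP, CH2Cl2, 0 °C to 40 °C
Reagents that add atoms: 4-acetoxybenzoyl chloride, CC(=O)Oc1ccc(cc1)C(Cl)=O
Why: DMAP-catalysed acylation (nucleophilic catalysis) esterifies the secondary C6 hydroxyl, while the tertiary C4 hydroxyl and the silyl ether do not react.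

Step 12
Reactants: 16 silyl ether ester
Product: 17 [(3S,3aS,4R,8S,8aS)-3,8-dihydroxy-6,8a-dimethyl-3-(propan-2-yl)-1,2,3,3a,4,5,8,8a-octahydroazulen-4-yl] 4-(acetyloxy)benzoate
Conditions: HF·pyridine, pyridine, THF, 0 °C to rt
Reagents that add atoms: none
Why: fluoride-mediated desilylation with buffered HF·pyridine cleaves the alkyl silyl ether, while the benzoate and the aryl acetate survive the weakly acidic medium.

Step 13
Reactants: 17 allylic alcohol
Product: 18 [(3S,3aS,4R,8S,8aS)-3-hydroxy-6,8a-dimethyl-8-[(3-methylbutanoyl)oxy]-3-(propan-2-yl)-1,2,3,3a,4,5,8,8a-octahydroazulen-4-yl] 4-(acetyloxy)benzoate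
Conditions: 3-methylbutanoyl chloride, pyridine, DMAP, CH2Cl2, 0 °C to rt
Reagents that add atoms: 3-methylbutanoyl chloride, CC(C)CC(Cl)=O
Why: DMAP-catalysed acylation of the only free secondary (allylic) hydroxyl, C10–OH; the tertiary hydroxyl stays free and C10 keeps its configuration.

Step 14
Reactants: 18 diester aryl acetate
Product: 19 [(3S,3aS,4R,8S,8aS)-3-hydroxy-6,8a-dimethyl-8-[(3-methylbutanoyl)oxy]-3-(propan-2-yl)-1,2,3,3a,4,5,8,8a-octahydroazulen-4-yl] 4-hydroxybenzoate (target)
Conditions: NH4OAc, MeOH/H2O (4:1), rt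
Reagents that add atoms: none
Why: chemoselective transesterification (methanolysis) of the phenolic acetate, whose phenoxide leaving group makes it far more reactive than the two alkyl esters, frees the phenol.

## Compound list

1 | nerol, (2Z)-3,7-dimethylocta-2,6-dien-1-ol | CC(C)=CCC/C(C)=C\CO | starting material
2 | neryl chloride, (2Z)-1-chloro-3,7-dimethylocta-2,6-diene | CC(C)=CCC/C(C)=C\CCl | intermediate
3 | neryl trichlorosilane, trichloro[(2Z)-3,7-dimethylocta-2,6-dien-1-yl]silane | CC(C)=CCC/C(C)=C\C[Si](Cl)(Cl)Cl | intermediate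
4 | acrolein, prop-2-enal | C=CC=O | starting material
5 | trichlorosilyl ether of 6 | C=C[C@H](O[Si](Cl)(Cl)Cl)[C@@](C=C)(C)CCC=C(C)C | intermediate (not isolated)
6 | (3S,4S)-4-ethenyl-4,8-dimethylnona-1,7-dien-3-ol | C=C[C@H](O)[C@@](C=C)(C)CCC=C(C)C | intermediate
7 | tert-butyl{[(3S,4S)-4-ethenyl-4,8-dimethylnona-1,7-dien-3-yl]oxy}dimethylsilane | C=C[C@H](O[Si](C)(C)C(C)(C)C)[C@@](C=C)(C)CCC=C(C)C | intermediate
8 | tert-butyl{[(3S,4S)-6-(3,3-dimethyloxiran-2-yl)-4-ethenyl-4-methylhex-1-en-3-yl]oxy}dimethylsilane, both oxirane epimers | C=C[C@H](O[Si](C)(C)C(C)(C)C)[C@@](C=C)(C)CCC1OC1(C)C | intermediate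
9 | (6S,7S)-7-[(tert-butyldimethylsilyl)oxy]-6-ethenyl-2,6-dimethylnon-8-en-3-one | C=C[C@H](O[Si](C)(C)C(C)(C)C)[C@@](C=C)(C)CCC(=O)C(C)C | intermediate
10 | cyclised alkylsamarium alkoxide (C4–O–SmI2, C6–SmI2), same configuration as 11 | C=C[C@H](O[Si](C)(C)C(C)(C)C)[C@@]1(C)CC[C@](O[Sm](I)I)(C(C)C)[C@@H]1C[Sm](I)I | intermediate (not isolated)
11 | (1S,2S,3S)-3-[(1S)-1-[(tert-butyldimethylsilyl)oxy]prop-2-en-1-yl]-2-(hydroxymethyl)-3-methyl-1-(propan-2-yl)cyclopentan-1-ol | C=C[C@H](O[Si](C)(C)C(C)(C)C)[C@@]1(C)CC[C@](O)(C(C)C)[C@@H]1CO | intermediate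
12 | (1R,2S,5S)-2-[(1S)-1-[(tert-butyldimethylsilyl)oxy]prop-2-en-1-yl]-5-hydroxy-2-methyl-5-(propan-2-yl)cyclopentane-1-carbaldehyde | C=C[C@H](O[Si](C)(C)C(C)(C)C)[C@@]1(C)CC[C@](O)(C(C)C)[C@@H]1C=O | intermediate
13 | diisopinocampheylborinate of 14 (boron on the C6 oxygen; Ipc groups from (−)-α-pinene) | C=C[C@H](O[Si](C)(C)C(C)(C)C)[C@@]1(C)CC[C@](O)(C(C)C)[C@@H]1[C@H](OB([C@H]2C[C@H]3C[C@@H]([C@@H]2C)C3(C)C)[C@H]2C[C@H]3C[C@@H]([C@@H]2C)C3(C)C)CC(C)=C | intermediate (not isolated)
14 | (1S,2S,3S)-3-[(1S)-1-[(tert-butyldimethylsilyl)oxy]prop-2-en-1-yl]-2-[(1R)-1-hydroxy-3-methylbut-3-en-1-yl]-3-methyl-1-(propan-2-yl)cyclopentan-1-ol | C=C[C@H](O[Si](C)(C)C(C)(C)C)[C@@]1(C)CC[C@](O)(C(C)C)[C@@H]1[C@H](O)CC(C)=C | intermediate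
15 | (3S,3aS,4R,8S,8aS)-8-[(tert-butyldimethylsilyl)oxy]-6,8a-dimethyl-3-(propan-2-yl)-1,2,3,3a,4,5,8,8a-octahydroazulene-3,4-diol | CC1=C[C@H](O[Si](C)(C)C(C)(C)C)[C@@]2(C)CC[C@](O)(C(C)C)[C@@H]2[C@H](O)C1 | intermediate
16 | [(3S,3aS,4R,8S,8aS)-8-[(tert-butyldimethylsilyl)oxy]-3-hydroxy-6,8a-dimethyl-3-(propan-2-yl)-1,2,3,3a,4,5,8,8a-octahydroazulen-4-yl] 4-(acetyloxy)benzoate | CC1=C[C@H](O[Si](C)(C)C(C)(C)C)[C@@]2(C)CC[C@](O)(C(C)C)[C@@H]2[C@H](OC(=O)c2ccc(OC(C)=O)cc2)C1 | intermediate
17 | [(3S,3aS,4R,8S,8aS)-3,8-dihydroxy-6,8a-dimethyl-3-(propan-2-yl)-1,2,3,3a,4,5,8,8a-octahydroazulen-4-yl] 4-(acetyloxy)benzoate | CC1=C[C@H](O)[C@@]2(C)CC[C@](O)(C(C)C)[C@@H]2[C@H](OC(=O)c2ccc(OC(C)=O)cc2)C1 | intermediate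
18 | [(3S,3aS,4R,8S,8aS)-3-hydroxy-6,8a-dimethyl-8-[(3-methylbutanoyl)oxy]-3-(propan-2-yl)-1,2,3,3a,4,5,8,8a-octahydroazulen-4-yl] 4-(acetyloxy)benzoate | CC1=C[C@H](OC(=O)CC(C)C)[C@@]2(C)CC[C@](O)(C(C)C)[C@@H]2[C@H](OC(=O)c2ccc(OC(C)=O)cc2)C1 | intermediate
19 | [(3S,3aS,4R,8S,8aS)-3-hydroxy-6,8a-dimethyl-8-[(3-methylbutanoyl)oxy]-3-(propan-2-yl)-1,2,3,3a,4,5,8,8a-octahydroazulen-4-yl] 4-hydroxybenzoate | CC1=C[C@H](OC(=O)CC(C)C)[C@@]2(C)CC[C@](O)(C(C)C)[C@@H]2[C@H](OC(=O)c2ccc(O)cc2)C1 | target

## Step count and risks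

Total steps: 14. Longest linear sequence: 14 steps (1 to 19).

The three steps most likely to fail:

Step 3. The catalytic allylation is known for aromatic and β-substituted conjugated aldehydes but has not been shown for acrolein, which is small and polymerisable, so yield or ee may be poor. The fallback sets out from 1 and comes back at 6. Nerol 1 is O-allylated (NaH, allyl bromide, THF) to neryl allyl ether F1. n-BuLi in THF at −78 °C lithiates the unsubstituted allyl CH2, and this α-oxy carbanion shifts onto C1 in a [2,3]-Wittig rearrangement; the Z-alkene gives the syn pair. The product is racemic 6, that is 6 mixed with its mirror image (3R,4R)-4-ethenyl-4,8-dimethylnona-1,7-dien-3-ol F2. Sharpless kinetic resolution (Ti(OiPr)4, L-(+)-diisopropyl tartrate, t-BuOOH 0.6 equiv, 4 Å sieves, CH2Cl2, −20 °C) epoxidises F2 and leaves 6, at most half of the material.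

Step 7. Capture of the alkylsamarium by O2 may be inefficient, and selectivity at C5 rests only on the size difference between the silyloxyallyl arm and the methyl group on C1. The fallback sets out from 9 and comes back at 11; it removes the first risk, not the second. The same SmI2/HMPA cyclisation is run, but 10 is quenched with iodine to give the isolable primary iodide (1S,2R,3S)-3-[(1S)-1-[(tert-butyldimethylsilyl)oxy]prop-2-en-1-yl]-2-(iodomethyl)-3-methyl-1-(propan-2-yl)cyclopentan-1-ol F3. A radical-chain oxygenation (Bu3SnH, air, toluene, rt) then converts the C–I bond into the C6–OH of 11.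

Step 9. Reagent control may be eroded on this very hindered, α-branched β-hydroxy aldehyde; a magnesium-chelated addition is predicted to favour the wrong C6 epimer. The fallback sets out from 12 and comes back at 15. 2-Methylallylmagnesium chloride (THF, −78 °C) is added without chiral control, giving 14 mixed with its C6 epimer F4. Ring-closing metathesis as in step 10 gives 15 mixed with the C6-epimeric bicyclic diol F5. Dess–Martin periodinane converts both into the single β-hydroxy ketone F6. Me4NBH(OAc)3 (MeCN/AcOH, −20 °C) then delivers hydride within the C4–O–B complex, from the face of the C4 hydroxyl, which is also the face opposite the angular methyl; this gives the 4R alcohol 15.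

Further compounds

F1 | step 3 | neryl allyl ether, (2Z)-3,7-dimethyl-1-(prop-2-en-1-yloxy)octa-2,6-diene | CC(C)=CCC/C(C)=C\COCC=C
F2 | step 3 | (3R,4R)-4-ethenyl-4,8-dimethylnona-1,7-dien-3-ol (enantiomer of 6) | C=C[C@@H](O)[C@](C=C)(C)CCC=C(C)C
F3 | step 7 | (1S,2R,3S)-3-[(1S)-1-[(tert-butyldimethylsilyl)oxy]prop-2-en-1-yl]-2-(iodomethyl)-3-methyl-1-(propan-2-yl)cyclopentan-1-ol | C=C[C@H](O[Si](C)(C)C(C)(C)C)[C@@]1(C)CC[C@](O)(C(C)C)[C@@H]1CI
F4 | step 9 | (1S,2S,3S)-3-[(1S)-1-[(tert-butyldimethylsilyl)oxy]prop-2-en-1-yl]-2-[(1S)-1-hydroxy-3-methylbut-3-en-1-yl]-3-methyl-1-(propan-2-yl)cyclopentan-1-ol (C6 epimer of 14) | C=C[C@H](O[Si](C)(C)C(C)(C)C)[C@@]1(C)CC[C@](O)(C(C)C)[C@@H]1[C@@H](O)CC(C)=C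
F5 | step 9 | (3S,3aS,4S,8S,8aS)-8-[(tert-butyldimethylsilyl)oxy]-6,8a-dimethyl-3-(propan-2-yl)-1,2,3,3a,4,5,8,8a-octahydroazulene-3,4-diol (C6 epimer of 15) | CC1=C[C@H](O[Si](C)(C)C(C)(C)C)[C@@]2(C)CC[C@](O)(C(C)C)[C@@H]2[C@@H](O)C1
F6 | step 9 | (3S,3aR,8S,8aS)-8-[(tert-butyldimethylsilyl)oxy]-3-hydroxy-6,8a-dimethyl-3-(propan-2-yl)-2,3,3a,5,8,8a-hexahydroazulen-4(1H)-one | CC1=C[C@H](O[Si](C)(C)C(C)(C)C)[C@@]2(C)CC[C@](O)(C(C)C)[C@@H]2C(=O)C1
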